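Both ring-A prenyl groups are disconnected at their aryl–CH2 bonds back to 1,1-dimethylallyl ethers on the neighbouring phenol oxygens O2 and O6. The key step exploits the fact that C3 and C5 each lie ortho to one of these oxygens, while the other ortho carbon, C1, is occupied by the aroyl group. Heating the bis-ether therefore sends both allyl units by [3,3] shifts only to C3 and C5, making two C–C bonds and unveiling both chelated phenols in one operation. The precursor is the 2,6-bis(2-methylbut-3-en-2-yl) ether of 2,6-dihydroxy-4-methoxy-4'-pivaloyloxybenzophenone, assembled from 1,3,5-trimethoxybenzene, 4-hydroxybenzoic acid and 3-chloro-3-methylbut-1-yne.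

Key step: step 6

Remark: the target has no stereocentre and no configurationally stable axis, so it is a single achiral compound and no step has to control stereochemistry.

Step 1
Reactants: 1 4-hydroxybenzoic acid
Product: 2 4-(pivaloyloxy)benzoic acid
Conditions: PivCl (1.1 equiv), NaOH (2.2 equiv), H2O/THF, 0 °C; then 1 M HCl
Reagents that add atoms: pivaloyl chloride, CC(C)(C)C(=O)Cl
Why: Schotten–Baumann O-acylation, in which the phenoxide is acylated in aqueous base while any mixed anhydride formed at the carboxylate hydrolyses back, so acidification should return the free acid carrying the hindered aryl ester.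

Step 2
Reactants: 2 4-(pivaloyloxy)benzoic acid; 3 1,3,5-trimethoxybenzene
Product: 5 (2,4,6-trimethoxyphenyl)[4-(pivaloyloxy)phenyl]methanone, via 4-(pivaloyloxy)benzoyl chloride 4 (not isolated)
Conditions: (COCl)2, DMF (cat.), CH2Cl2, 0 °C → rt; concentrate; then 3, AlCl3 (1.3 equiv), CH2Cl2, 0 °C; aq. HCl
Reagents that add atoms: none
Why: DMF-catalysed acid chloride formation followed by Friedel–Crafts acylation, where the symmetrical electron-rich arene 3 can give only one mono-ketone, the product is deactivated towards a second acylation, and any ortho-demethylated material is simply an intermediate of step 3.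

Step 3
Reactants: 5 (2,4,6-trimethoxyphenyl)[4-(pivaloyloxy)phenyl]methanone
Product: 7 (2,6-dihydroxy-4-methoxyphenyl)[4-(pivaloyloxy)phenyl]methanone, via mono-demethylated ketone 6 (not isolated)
Conditions: AlCl3 (4 equiv), CH2Cl2, 0 °C → rt; ice/1 M HCl
Reagents that add atoms: none
Why: Carbonyl-assisted Lewis-acid ether cleavage, in which aluminium bound at the ketone activates each flanking methoxy group in turn for SN2 demethylation by chloride, whereas the 4-methoxy group has no neighbouring carbonyl and such aryl methyl ethers are not cleaved by AlCl3 in CH2Cl2 at room temperature.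

Step 4
Reactants: 7 (2,6-dihydroxy-4-methoxyphenyl)[4-(pivaloyloxy)phenyl]methanone; 8 3-chloro-3-methylbut-1-yne
Product: 10 [4-methoxy-2,6-bis(2-methylbut-3-yn-2-yloxy)phenyl][4-(pivaloyloxy)phenyl]methanone, via mono-propargyl ether 9 (not isolated)
Conditions: 8 (3 equiv), CuCl2·2H2O (2 mol %), DBU (3.5 equiv), MeCN, N2, 0 °C → rt
Reagents that add atoms: none
Why: Copper-catalysed propargylic etherification of phenols with a tertiary propargylic chloride, in which the copper acetylide ionises to an allenylidene-type electrophile that the DBU phenoxide captures at the tertiary carbon, while the hindered pivalate resists amidine-mediated acyl transfer.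

Step 5
Reactants: 10 [4-methoxy-2,6-bis(2-methylbut-3-yn-2-yloxy)phenyl][4-(pivaloyloxy)phenyl]methanone
Product: 12 [4-methoxy-2,6-bis(2-methylbut-3-en-2-yloxy)phenyl][4-(pivaloyloxy)phenyl]methanone, via half-reduced enyne ether 11 (not isolated)
Conditions: H2 (1 atm), Lindlar catalyst, quinoline, EtOAc, rt; stopped after 2 equiv H2
Reagents that add atoms: none
Why: Lindlar semi-hydrogenation, in which the poisoned palladium catalyst reduces terminal alkynes to vinyl groups and should stop there when hydrogen uptake is limited, leaving the diaryl ketone, the aryl ester and the tertiary ethers untouched.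

Step 6
Reactants: 12 [4-methoxy-2,6-bis(2-methylbut-3-en-2-yloxy)phenyl][4-(pivaloyloxy)phenyl]methanone
Product: 14 [2,6-dihydroxy-4-methoxy-3,5-bis(3-methylbut-2-en-1-yl)phenyl][4-(pivaloyloxy)phenyl]methanone (vismiaphenone D 4'-O-pivalate), via mono-rearranged phenol 13 (not isolated)
Conditions: PhNEt2 (degassed), 140 °C, Ar
Reagents that add atoms: none
Why: Each 1,1-dimethylallyl ether should undergo a concerted chair-like [3,3]-sigmatropic shift in which the vinyl CH2 terminus bonds to the unsubstituted ortho carbon as the O–CMe2 bond breaks, and the ortho-dienone so formed enolises to a phenol hydrogen-bonded to the ketone; the first shift gives 13 and the second, at the other ether, gives 14. This is the aromatic Claisen rearrangement of aryl 1,1-dimethylallyl ethers to ortho-prenylphenols, a well-established reaction type. No ring is closed and no stereocentre is formed; the allylic transposition of the [3,3] shift turns each reverse-prenyl ether into a normal prenyl chain with its trisubstituted alkene. The step needs regioselectivity (C3 and C5 rather than C1) and needs the concerted pathway to win over ionisation of the tertiary ether. The aroyl group on C1 secures the first, since each ether oxygen has only one ortho C–H position and a shift to C1 would give a non-enolisable dienone that can revert; the weakly basic, non-polar amine solvent and the barrier-lowering gem-dimethyl group secure the second by scavenging acid and allowing a moderate temperature.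

Step 7
Reactants: 14 [2,6-dihydroxy-4-methoxy-3,5-bis(3-methylbut-2-en-1-yl)phenyl][4-(pivaloyloxy)phenyl]methanone
Product: 15 [2,6-dihydroxy-4-methoxy-3,5-bis(3-methylbut-2-en-1-yl)phenyl](4-hydroxyphenyl)methanone (vismiaphenone D)
Conditions: K2CO3 (3 equiv), MeOH (degassed), rt; then 1 M HCl to pH 5, 0 °C
Reagents that add atoms: none
Why: Base-mediated methanolysis (transesterification) of an aryl ester, in which methoxide attacks the pivalate and expels the stabilised 4-acylphenoxide while the prenyl groups, the ketone and the methyl ether are inert to carbonate in methanol.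

Compound list
1 | 4-hydroxybenzoic acid | O=C(O)c1ccc(O)cc1 | starting material
2 | 4-(pivaloyloxy)benzoic acid | CC(C)(C)C(=O)Oc1ccc(cc1)C(=O)O | intermediate
3 | 1,3,5-trimethoxybenzene | COc1cc(OC)cc(OC)c1 | starting material
4 | 4-(pivaloyloxy)benzoyl chloride | CC(C)(C)C(=O)Oc1ccc(cc1)C(=O)Cl | intermediate
5 | (2,4,6-trimethoxyphenyl)[4-(pivaloyloxy)phenyl]methanone | COc1cc(OC)c(C(=O)c2ccc(OC(=O)C(C)(C)C)cc2)c(OC)c1 | intermediate
6 | (2-hydroxy-4,6-dimethoxyphenyl)[4-(pivaloyloxy)phenyl]methanone | COc1cc(O)c(C(=O)c2ccc(OC(=O)C(C)(C)C)cc2)c(OC)c1 | intermediate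
7 | (2,6-dihydroxy-4-methoxyphenyl)[4-(pivaloyloxy)phenyl]methanone | COc1cc(O)c(C(=O)c2ccc(OC(=O)C(C)(C)C)cc2)c(O)c1 | intermediate
8 | 3-chloro-3-methylbut-1-yne | CC(C)(Cl)C#C | starting material
9 | [2-hydroxy-4-methoxy-6-(2-methylbut-3-yn-2-yloxy)phenyl][4-(pivaloyloxy)phenyl]methanone | COc1cc(O)c(C(=O)c2ccc(OC(=O)C(C)(C)C)cc2)c(OC(C)(C)C#C)c1 | intermediate
10 | [4-methoxy-2,6-bis(2-methylbut-3-yn-2-yloxy)phenyl][4-(pivaloyloxy)phenyl]methanone | COc1cc(OC(C)(C)C#C)c(C(=O)c2ccc(OC(=O)C(C)(C)C)cc2)c(OC(C)(C)C#C)c1 | intermediate
11 | [4-methoxy-2-(2-methylbut-3-en-2-yloxy)-6-(2-methylbut-3-yn-2-yloxy)phenyl][4-(pivaloyloxy)phenyl]methanone | COc1cc(OC(C)(C)C=C)c(C(=O)c2ccc(OC(=O)C(C)(C)C)cc2)c(OC(C)(C)C#C)c1 | intermediate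
12 | [4-methoxy-2,6-bis(2-methylbut-3-en-2-yloxy)phenyl][4-(pivaloyloxy)phenyl]methanone | COc1cc(OC(C)(C)C=C)c(C(=O)c2ccc(OC(=O)C(C)(C)C)cc2)c(OC(C)(C)C=C)c1 | intermediate
13 | [2-hydroxy-4-methoxy-3-(3-methylbut-2-en-1-yl)-6-(2-methylbut-3-en-2-yloxy)phenyl][4-(pivaloyloxy)phenyl]methanone | COc1cc(OC(C)(C)C=C)c(C(=O)c2ccc(OC(=O)C(C)(C)C)cc2)c(O)c1CC=C(C)C | intermediate
14 | [2,6-dihydroxy-4-methoxy-3,5-bis(3-methylbut-2-en-1-yl)phenyl][4-(pivaloyloxy)phenyl]methanone | COc1c(CC=C(C)C)c(O)c(C(=O)c2ccc(OC(=O)C(C)(C)C)cc2)c(O)c1CC=C(C)C | intermediate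
15 | vismiaphenone D, [2,6-dihydroxy-4-methoxy-3,5-bis(3-methylbut-2-en-1-yl)phenyl](4-hydroxyphenyl)methanone | COc1c(CC=C(C)C)c(O)c(C(=O)c2ccc(O)cc2)c(O)c1CC=C(C)C | target

Total step count: 7. Longest linear sequence: 7 steps (from 4-hydroxybenzoic acid; the route is fully linear).

Steps most likely to fail

Step 6. Heterolysis of the tertiary C–O bond may outrun the concerted shift, giving loss of isoprene and return of the phenols. The second rearrangement may also stall, or the new ortho-prenylphenol may cyclise onto its alkene under adventitious acid. The fallback replaces the [3,3] shift by a clay-promoted [1,3] O-to-C prenyl shift. It sets out from 7, whose two phenols are O-alkylated with prenyl bromide (K2CO3, acetone, reflux) to give [4-methoxy-2,6-bis(3-methylbut-2-enyloxy)phenyl][4-(pivaloyloxy)phenyl]methanone F1. Treatment of this ether with montmorillonite K10 in CH2Cl2 at 0 °C should move each prenyl group to carbon. The ortho and para positions open to each migrating group are C3 and C5, so either mode of migration leads to 14, where the route is rejoined before step 7.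

Step 4. The second etherification may stop because the remaining phenol is locked in a hydrogen bond to the ketone and shielded by the first tertiary ether, while base-induced elimination consumes 8. The fallback installs the two prenyl groups one after the other. It sets out from 7, which with 1.1 equiv of 8 under the same copper/DBU conditions should stop at the mono-ether 9, here isolated. Lindlar semi-hydrogenation should give [2-hydroxy-4-methoxy-6-(2-methylbut-3-en-2-yloxy)phenyl][4-(pivaloyloxy)phenyl]methanone F2. Heating in PhNEt2 should rearrange it to [2,6-dihydroxy-4-methoxy-3-(3-methylbut-2-en-1-yl)phenyl][4-(pivaloyloxy)phenyl]methanone F3. In F3 the phenol at C6 is the less hindered one, so a second copper-catalysed etherification with 8 should give [2-hydroxy-4-methoxy-3-(3-methylbut-2-en-1-yl)-6-(2-methylbut-3-yn-2-yloxy)phenyl][4-(pivaloyloxy)phenyl]methanone F4. Semi-hydrogenation of F4 returns to the route at 13, which rearranges to 14 under the conditions of step 6.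

Step 3. Demethylation may halt after the first ortho ether once the aluminium phenoxide chelates the ketone, or prolonged Lewis-acid exposure may ionise the aryl pivalate. The fallback brings in the two ortho oxygens as acetals so that no methyl ether has to be cleaved. It sets out from 2, converted to acid chloride 4 as in step 2. Commercial 5-methoxyresorcinol is converted with chloromethyl methyl ether and i-Pr2NEt (CH2Cl2) into 1-methoxy-3,5-bis(methoxymethoxy)benzene F5. Directed ortho-lithiation (n-BuLi, THF, 0 °C) between the two acetal oxygens should give [4-methoxy-2,6-bis(methoxymethoxy)phenyl]lithium F6. Inverse addition of F6 to 4 at −78 °C should give [4-methoxy-2,6-bis(methoxymethoxy)phenyl][4-(pivaloyloxy)phenyl]methanone F7, whose doubly ortho-substituted ketone is too hindered for a second addition. Acetal hydrolysis (2 M HCl, THF, 40 °C) then returns to the route at 7.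

Further compounds
F1 | step 6 | [4-methoxy-2,6-bis(3-methylbut-2-enyloxy)phenyl][4-(pivaloyloxy)phenyl]methanone | COc1cc(OCC=C(C)C)c(C(=O)c2ccc(OC(=O)C(C)(C)C)cc2)c(OCC=C(C)C)c1
F2 | step 4 | [2-hydroxy-4-methoxy-6-(2-methylbut-3-en-2-yloxy)phenyl][4-(pivaloyloxy)phenyl]methanone | COc1cc(O)c(C(=O)c2ccc(OC(=O)C(C)(C)C)cc2)c(OC(C)(C)C=C)c1
F3 | step 4 | [2,6-dihydroxy-4-methoxy-3-(3-methylbut-2-en-1-yl)phenyl][4-(pivaloyloxy)phenyl]methanone | COc1cc(O)c(C(=O)c2ccc(OC(=O)C(C)(C)C)cc2)c(O)c1CC=C(C)C
F4 | step 4 | [2-hydroxy-4-methoxy-3-(3-methylbut-2-en-1-yl)-6-(2-methylbut-3-yn-2-yloxy)phenyl][4-(pivaloyloxy)phenyl]methanone | COc1cc(OC(C)(C)C#C)c(C(=O)c2ccc(OC(=O)C(C)(C)C)cc2)c(O)c1CC=C(C)C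
F5 | step 3 | 1-methoxy-3,5-bis(methoxymethoxy)benzene | COCOc1cc(OC)cc(OCOC)c1
F6 | step 3 | [4-methoxy-2,6-bis(methoxymethoxy)phenyl]lithium | [Li]c1c(OCOC)cc(OC)cc1OCOC
F7 | step 3 | [4-methoxy-2,6-bis(methoxymethoxy)phenyl][4-(pivaloyloxy)phenyl]methanone | COCOc1cc(OC)cc(OCOC)c1C(=O)c1ccc(OC(=O)C(C)(C)C)cc1
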